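**Plan**
- Retrosynthetic cuts, in order: the C8–O ester bond; the C4=C5 olefin (ring-closing metathesis); the lactone O–C6 bond (allylic C–H lactonization); the C1/C10 epoxide oxygen; C11–C12 (carbonylation); C7–C8 (aldol); C2–C3 (allyl–allyl coupling).
- Forward: a C8–C4 dienal (Z olefin taken from a six-membered lactone) and a pentenoyl imide give an open-chain 2-methylene acid. The γ-lactone ring is closed first (O–C6), the ten-membered ring second (C4=C5), and the side-chain ester is attached last.
- Enabling feature: C6 is a methylene that is allylic to C5 (a vinyl group in the precursor) and γ to the C12 carboxyl through C11–C7. Oxidative C–H/O–H coupling can therefore close the five-membered ring O–C6–C7–C11–C12 without a leaving group on C6, and the same vinyl group then becomes C5 of the ring olefin.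
- Stereochemistry: C7/C8 from an auxiliary-controlled syn-aldol; C1/C10 from reagent-controlled epoxidation of the Z olefin; C6 from C7 in the key step (trans-lactone); Z-C4=C5 from ring strain in the ten-membered ring; C2′/C3′ from a Sharpless epoxidation.

Key step: step 13

Remark: locants C1–C15 follow germacrane numbering (C12 lactone carbonyl, C13 exocyclic methylene); the target is read as the (4Z)-olefin with a cis-fused (1S,10R)-epoxide and a (2S,3R)-2,3-dimethyloxirane-2-carboxylate.
Remark: 1, 4 (as THF solution), 7, 8 and 22 are taken as catalogue compounds.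
Remark: the facial sense of step 12 is assigned from the spiro transition-state model; should it prove opposite, the enantiomeric (D-fructose-derived) ketone is used and nothing else changes.

**Route**

Step 1
Reactants: 1 4-methyl-5,6-dihydro-2H-pyran-2-one
Product: 2 (2Z)-3-methylpent-2-ene-1,5-diol
Conditions: i-Bu2AlH (3.5 equiv), CH2Cl2, −78 to 0 °C; aq. potassium sodium tartrate
Reagents that add atoms: none
Why: Exhaustive 1,2-hydride reduction of the unsaturated lactone should open the ring to the diol, the Z geometry of the future C10=C1 olefin being fixed by the six-membered ring of 1.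

Step 2
Reactants: 2 (2Z)-3-methylpent-2-ene-1,5-diol
Product: 3 (3Z)-5-chloro-3-methylpent-3-en-1-ol
Conditions: NCS, Me2S, CH2Cl2, −20 to 0 °C
Reagents that add atoms: N-chlorosuccinimide, O=C1CCC(=O)N1Cl
Why: Corey–Kim chlorination converts only the allylic alkoxysulfonium ion into the chloride (SN2 by chloride), the saturated primary hydroxyl being returned on work-up, and the olefin geometry is untouched.

Step 3
Reactants: 3 (3Z)-5-chloro-3-methylpent-3-en-1-ol; 4 2-methylallylmagnesium chloride
Product: 5 (3Z)-3,7-dimethylocta-3,7-dien-1-ol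
Conditions: 3 added to 4 (2.5 equiv), THF, −20 to 0 °C; aq. NH4Cl
Reagents that add atoms: none
Why: Allyl–allyl coupling by SN2 displacement of the primary allylic chloride with the symmetrical allyl Grignard reagent should form C2–C3 with retention of the Z olefin, attack at the fully substituted γ-carbon and ring closure by the poorly nucleophilic magnesium alkoxide being slower.

Step 4
Reactants: 5 (3Z)-3,7-dimethylocta-3,7-dien-1-ol
Product: 6 (3Z)-3,7-dimethylocta-3,7-dienal
Conditions: Dess–Martin periodinane, NaHCO3, CH2Cl2, 0 °C; used at once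
Reagents that add atoms: none
Why: Dess–Martin oxidation under buffered, non-basic conditions should give the β,γ-unsaturated aldehyde without migration of the Z olefin into conjugation.

Step 5
Reactants: 7 (S)-4-benzyloxazolidin-2-one; 8 pent-4-enoyl chloride
Product: 9 (S)-4-benzyl-3-(pent-4-enoyl)oxazolidin-2-one
Conditions: Et3N, DMAP (cat.), CH2Cl2, 0 °C to rt
Reagents that add atoms: none
Why: DMAP-catalysed N-acylation of the oxazolidinone by the acid chloride, in which the stereocenter of the auxiliary is not involved.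

Step 6
Reactants: 9 (S)-4-benzyl-3-(pent-4-enoyl)oxazolidin-2-one; 6 (3Z)-3,7-dimethylocta-3,7-dienal
Product: 11 (S)-4-benzyl-3-[(2S,3R,5Z)-2-allyl-3-hydroxy-5,9-dimethyldeca-5,9-dienoyl]oxazolidin-2-one, via dibutylboron Z-enolate 10 (not isolated)
Conditions: Bu2BOTf, i-Pr2NEt, CH2Cl2, −78 to 0 °C; 6, −78 °C; then pH 7 buffer, MeOH, H2O2, 0 °C
Reagents that add atoms: none
Why: Evans syn-aldol reaction, in which the Z-boron enolate reacts through a chair (Zimmerman–Traxler) transition state on the face opposite to the benzyl group, should set C7 and C8 as the 7,8-syn pair with the absolute configuration of the target.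

Step 7
Reactants: 11 (S)-4-benzyl-3-[(2S,3R,5Z)-2-allyl-3-hydroxy-5,9-dimethyldeca-5,9-dienoyl]oxazolidin-2-one
Product: 12 (2S,3R,5Z)-2-allyl-3-hydroxy-N-methoxy-N,5,9-trimethyldeca-5,9-dienamide
Conditions: MeNH(OMe)·HCl, AlMe3, CH2Cl2, −20 to 0 °C; aq. potassium sodium tartrate
Reagents that add atoms: N,O-dimethylhydroxylamine hydrochloride, CNOC.Cl
Why: Aluminium amide transamination of the β-hydroxy imide (assisted by the free hydroxyl) should give the Weinreb amide and return the auxiliary 7 without touching C7 or C8.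

Step 8
Reactants: 12 (2S,3R,5Z)-2-allyl-3-hydroxy-N-methoxy-N,5,9-trimethyldeca-5,9-dienamide
Product: 13 (2S,3R,5Z)-2-allyl-3-[(tert-butyldimethylsilyl)oxy]-N-methoxy-N,5,9-trimethyldeca-5,9-dienamide
Conditions: TBSOTf, 2,6-lutidine, CH2Cl2, −78 to 0 °C
Reagents that add atoms: tert-butyldimethylsilyl trifluoromethanesulfonate, CC(C)(C)[Si](C)(C)OS(=O)(=O)C(F)(F)F
Why: Silylation of the secondary alcohol protects O8 as an ether that is a poor leaving group, so that the later enolate chemistry cannot eliminate it.

Step 9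
Reactants: 13 (2S,3R,5Z)-2-allyl-3-[(tert-butyldimethylsilyl)oxy]-N-methoxy-N,5,9-trimethyldeca-5,9-dienamide
Product: 14 (3S,4R,6Z)-3-allyl-4-[(tert-butyldimethylsilyl)oxy]-6,10-dimethylundeca-6,10-dien-2-one
Conditions: MeMgBr, THF, −78 to 0 °C; aq. NH4Cl
Reagents that add atoms: methylmagnesium bromide, C[Mg]Br
Why: Grignard addition to the Weinreb amide stops at the chelated tetrahedral intermediate and should give the methyl ketone on work-up, so that C11 now carries the future C13.

Step 10
Reactants: 14 (3S,4R,6Z)-3-allyl-4-[(tert-butyldimethylsilyl)oxy]-6,10-dimethylundeca-6,10-dien-2-one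
Product: 16 (3S,4R,6Z)-3-allyl-4-[(tert-butyldimethylsilyl)oxy]-6,10-dimethylundeca-1,6,10-trien-2-yl trifluoromethanesulfonate, via potassium enolate 15 (not isolated)
Conditions: KN(SiMe3)2, THF, −78 °C; then PhNTf2, −78 to −40 °C
Reagents that add atoms: N-phenylbis(trifluoromethanesulfonimide), O=S(=O)(N(c1ccccc1)S(=O)(=O)C(F)(F)F)C(F)(F)F
Why: Kinetic deprotonation of the methyl ketone at the unhindered methyl group and O-sulfonylation of the enolate should give the 2-triflyloxy-1-alkene and leave the tertiary C7–H untouched.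

Step 11
Reactants: 16 (3S,4R,6Z)-3-allyl-4-[(tert-butyldimethylsilyl)oxy]-6,10-dimethylundeca-1,6,10-trien-2-yl trifluoromethanesulfonate
Product: 17 (3R,4R,6Z)-3-allyl-4-[(tert-butyldimethylsilyl)oxy]-6,10-dimethyl-2-methylideneundeca-6,10-dienoic acid
Conditions: Pd(OAc)2 (5 mol %), PPh3, i-Pr2NEt, CO (1 atm), DMF/H2O, 50 °C; then aq. NaH2PO4
Reagents that add atoms: carbon monoxide, [C-]#[O+]; water, O
Why: Palladium-catalysed hydroxycarbonylation of the enol triflate (oxidative addition to zerovalent palladium, CO insertion, hydrolysis of the acylpalladium) should install C12 and give the 2-methylene acid without any metal hydride that could move the olefins.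

Step 12
Reactants: 17 (3R,4R,6Z)-3-allyl-4-[(tert-butyldimethylsilyl)oxy]-6,10-dimethyl-2-methylideneundeca-6,10-dienoic acid
Product: 18 (3R,4R)-3-allyl-4-[(tert-butyldimethylsilyl)oxy]-2-methylidene-5-[(2R,3S)-2-methyl-3-(3-methylbut-3-en-1-yl)oxiran-2-yl]pentanoic acid
Conditions: ent-Shi ketone (1,2:4,5-di-O-isopropylidene-L-erythro-2,3-hexodiulo-2,6-pyranose, 30 mol %), KHSO5 (as 2KHSO5·KHSO4·K2SO4), K2CO3, Bu4NHSO4, MeCN/CH2(OMe)2/aq. Na2B4O7 buffer, 0 °C; then NaH2PO4 to pH 5
Reagents that add atoms: potassium peroxymonosulfate, [K+].[O-]S(=O)(=O)OO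
Why: Shi epoxidation, in which the chiral dioxirane reacts fastest with the electron-rich trisubstituted C1=C10 olefin (the monosubstituted, 1,1-disubstituted and acrylic olefins are slower) and, through the spiro transition state of the L-series ketone, should deliver oxygen by stereospecific syn addition to the face of the Z olefin that gives the cis (10R,1S)-epoxide.

Step 13
Reactants: 18 (3R,4R)-3-allyl-4-[(tert-butyldimethylsilyl)oxy]-2-methylidene-5-[(2R,3S)-2-methyl-3-(3-methylbut-3-en-1-yl)oxiran-2-yl]pentanoic acid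
Product: 19 (4S,5R)-4-{(1R)-1-[(tert-butyldimethylsilyl)oxy]-2-[(2R,3S)-2-methyl-3-(3-methylbut-3-en-1-yl)oxiran-2-yl]ethyl}-3-methylidene-5-vinyloxolan-2-one
Conditions: Pd(OAc)2·PhS(O)CH2CH2S(O)Ph (10 mol %), 1,4-benzoquinone (2 equiv), CH2Cl2 (10 mM), 45 °C
Reagents that add atoms: none
Why: Divalent palladium, bound to the carboxylate and the bis-sulfoxide, cleaves an allylic C6–H bond of the only monosubstituted olefin to give a π-allylpalladium carboxylate, and benzoquinone-promoted C–O bond formation at the internal allyl terminus releases the lactone and zerovalent palladium, which benzoquinone reoxidises. The closest known reaction type is the Pd(OAc)2/bis-sulfoxide allylic C–H oxidation of terminal olefins by tethered carboxylic acids (macrolactones and 1,4-dioxan-2-ones). The five-membered ring O–C6–C7–C11–C12 closes in the 5-exo mode, the oxygen attacking allyl terminus C6 and the C5=CH2 vinyl group staying outside the ring. C6 is the only new stereocenter and is controlled by C7: the π-allyl faces interconvert by π–σ–π isomerisation through the unsubstituted terminus, and closure should go through the arrangement that places the vinyl group trans to the bulky C8 side chain (allylic strain minimised), giving the (6R) trans-lactone. The step needs site selectivity (C6–H, not the allylic positions of the 1,1-disubstituted olefin), branched regioselectivity (γ-lactone, not the seven-membered linear ester or a Wacker-type δ-lactone) and tolerance of the epoxide and silyl ether; the catalyst's preference for monosubstituted olefins, the 1,4-relationship of C12 and C6 and the near-neutral conditions should secure these.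

Step 14
Reactants: 19 (4S,5R)-4-{(1R)-1-[(tert-butyldimethylsilyl)oxy]-2-[(2R,3S)-2-methyl-3-(3-methylbut-3-en-1-yl)oxiran-2-yl]ethyl}-3-methylidene-5-vinyloxolan-2-one
Product: 20 (1S,6R,7S,8R,10R,4Z)-8-[(tert-butyldimethylsilyl)oxy]-1,10-epoxygermacra-4,11(13)-dien-12,6-olide
Conditions: second-generation Hoveyda–Grubbs catalyst (H2IMes)Cl2Ru=CH(C6H4-2-O-i-Pr) (10 mol %), toluene (1 mM), 80 °C
Reagents that add atoms: none
Why: Ring-closing metathesis between the C6 vinyl group and the 1,1-disubstituted C4 olefin should close the ten-membered ring with loss of ethylene, the trisubstituted C4=C5 olefin being expected Z because the E isomer is more strained in a ten-membered ring that already holds the cis-epoxide and the trans-lactone, and no other olefin pair can close an unstrained ring.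

Step 15
Reactants: 20 (1S,6R,7S,8R,10R,4Z)-8-[(tert-butyldimethylsilyl)oxy]-1,10-epoxygermacra-4,11(13)-dien-12,6-olide
Product: 21 (1S,6R,7R,8R,10R,4Z)-1,10-epoxy-8-hydroxygermacra-4,11(13)-dien-12,6-olide
Conditions: Bu4NF, AcOH, THF, 0 °C to rt
Reagents that add atoms: none
Why: Fluoride desilylation buffered with acetic acid should free O8 without opening the epoxide, adding to the methylene lactone or moving the acyl group from O6 to O8.

Step 16
Reactants: 22 (E)-2-methylbut-2-en-1-ol
Product: 23 [(2R,3R)-2,3-dimethyloxiran-2-yl]methanol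
Conditions: Ti(O-i-Pr)4 (10 mol %), D-(−)-diisopropyl tartrate (12 mol %), t-BuOOH, 4 Å MS, CH2Cl2, −20 °C
Reagents that add atoms: tert-butyl hydroperoxide, CC(C)(C)OO
Why: Sharpless asymmetric epoxidation, in which the titanium–D-(−)-tartrate catalyst delivers oxygen to one face of the allylic alcohol, should give the (2R,3R)-epoxy alcohol by syn addition to the E olefin.

Step 17
Reactants: 23 [(2R,3R)-2,3-dimethyloxiran-2-yl]methanol
Product: 24 (2S,3R)-2,3-dimethyloxirane-2-carboxylic acid
Conditions: RuCl3·xH2O (2 mol %), NaIO4, CCl4/MeCN/H2O, rt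
Reagents that add atoms: water, O; sodium periodate, [Na+].[O-]I(=O)(=O)=O
Why: Ruthenium-catalysed periodate oxidation (RuO4 formed in the flask) should take the primary alcohol to the glycidic acid without touching the epoxide stereocenters, the C2 descriptor changing to S by priority only.

Step 18
Reactants: 24 (2S,3R)-2,3-dimethyloxirane-2-carboxylic acid; 21 (1S,6R,7R,8R,10R,4Z)-1,10-epoxy-8-hydroxygermacra-4,11(13)-dien-12,6-olide
Product: 26 CNP0165580.2, via mixed anhydride 25 (not isolated)
Conditions: 24, 2,4,6-trichlorobenzoyl chloride, Et3N, THF, rt; then 21, DMAP, toluene, rt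
Reagents that add atoms: none
Why: Yamaguchi esterification, in which the mixed anhydride acylates the hindered secondary O8 under DMAP catalysis, should give the target with retention at C8 and no change at any other stereocenter.

**Compound list**
1 | 4-methyl-5,6-dihydro-2H-pyran-2-one (anhydromevalonolactone) | CC1=CC(=O)OCC1 | starting material
2 | (2Z)-3-methylpent-2-ene-1,5-diol | OCC/C(C)=C\CO | intermediate
3 | (3Z)-5-chloro-3-methylpent-3-en-1-ol | OCC/C(C)=C\CCl | intermediate
4 | 2-methylallylmagnesium chloride | CC(=C)C[Mg]Cl | starting material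
5 | (3Z)-3,7-dimethylocta-3,7-dien-1-ol | OCC/C(C)=C\CCC(C)=C | intermediate
6 | (3Z)-3,7-dimethylocta-3,7-dienal | O=CC/C(C)=C\CCC(C)=C | intermediate
7 | (S)-4-benzyloxazolidin-2-one | O=C1OC[C@H](Cc2ccccc2)N1 | starting material
8 | pent-4-enoyl chloride | C=CCCC(Cl)=O | starting material
9 | (S)-4-benzyl-3-(pent-4-enoyl)oxazolidin-2-one | C=CCCC(=O)N1C(=O)OC[C@@H]1Cc1ccccc1 | intermediate
10 | dibutylboron (Z)-enolate of 9 (not isolated) | CCCCB(CCCC)O/C(=C\CC=C)N1C(=O)OC[C@@H]1Cc1ccccc1 | intermediate
11 | (S)-4-benzyl-3-[(2S,3R,5Z)-2-allyl-3-hydroxy-5,9-dimethyldeca-5,9-dienoyl]oxazolidin-2-one | O=C(N1C(=O)OC[C@@H]1Cc1ccccc1)[C@@H](CC=C)[C@H](O)C/C(C)=C\CCC(C)=C | intermediate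
12 | (2S,3R,5Z)-2-allyl-3-hydroxy-N-methoxy-N,5,9-trimethyldeca-5,9-dienamide | CON(C)C(=O)[C@@H](CC=C)[C@H](O)C/C(C)=C\CCC(C)=C | intermediate
13 | (2S,3R,5Z)-2-allyl-3-[(tert-butyldimethylsilyl)oxy]-N-methoxy-N,5,9-trimethyldeca-5,9-dienamide | CON(C)C(=O)[C@@H](CC=C)[C@H](O[Si](C)(C)C(C)(C)C)C/C(C)=C\CCC(C)=C | intermediate
14 | (3S,4R,6Z)-3-allyl-4-[(tert-butyldimethylsilyl)oxy]-6,10-dimethylundeca-6,10-dien-2-one | CC(=O)[C@@H](CC=C)[C@H](O[Si](C)(C)C(C)(C)C)C/C(C)=C\CCC(C)=C | intermediate
15 | potassium enolate of 14, deprotonated at the methyl group (not isolated) | [K+].[O-]C(=C)[C@@H](CC=C)[C@H](O[Si](C)(C)C(C)(C)C)C/C(C)=C\CCC(C)=C | intermediate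
16 | (3S,4R,6Z)-3-allyl-4-[(tert-butyldimethylsilyl)oxy]-6,10-dimethylundeca-1,6,10-trien-2-yl trifluoromethanesulfonate | C=C(OS(=O)(=O)C(F)(F)F)[C@@H](CC=C)[C@H](O[Si](C)(C)C(C)(C)C)C/C(C)=C\CCC(C)=C | intermediate
17 | (3R,4R,6Z)-3-allyl-4-[(tert-butyldimethylsilyl)oxy]-6,10-dimethyl-2-methylideneundeca-6,10-dienoic acid | C=C(C(=O)O)[C@@H](CC=C)[C@H](O[Si](C)(C)C(C)(C)C)C/C(C)=C\CCC(C)=C | intermediate
18 | (3R,4R)-3-allyl-4-[(tert-butyldimethylsilyl)oxy]-2-methylidene-5-[(2R,3S)-2-methyl-3-(3-methylbut-3-en-1-yl)oxiran-2-yl]pentanoic acid | C=C(C(=O)O)[C@@H](CC=C)[C@H](O[Si](C)(C)C(C)(C)C)C[C@@]1(C)O[C@H]1CCC(C)=C | intermediate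
19 | (4S,5R)-4-{(1R)-1-[(tert-butyldimethylsilyl)oxy]-2-[(2R,3S)-2-methyl-3-(3-methylbut-3-en-1-yl)oxiran-2-yl]ethyl}-3-methylidene-5-vinyloxolan-2-one | C=C1C(=O)O[C@H](C=C)[C@H]1[C@H](O[Si](C)(C)C(C)(C)C)C[C@@]2(C)O[C@H]2CCC(C)=C | intermediate
20 | (1S,6R,7S,8R,10R,4Z)-8-[(tert-butyldimethylsilyl)oxy]-1,10-epoxygermacra-4,11(13)-dien-12,6-olide | C=C1C(=O)O[C@@H]2/C=C(/C)CC[C@@H]3O[C@]3(C)C[C@@H](O[Si](C)(C)C(C)(C)C)[C@@H]12 | intermediate
21 | (1S,6R,7R,8R,10R,4Z)-1,10-epoxy-8-hydroxygermacra-4,11(13)-dien-12,6-olide | C=C1C(=O)O[C@@H]2/C=C(/C)CC[C@@H]3O[C@]3(C)C[C@@H](O)[C@@H]12 | intermediate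
22 | (E)-2-methylbut-2-en-1-ol | C/C=C(\C)CO | starting material
23 | [(2R,3R)-2,3-dimethyloxiran-2-yl]methanol | OC[C@@]1(C)O[C@@H]1C | intermediate
24 | (2S,3R)-2,3-dimethyloxirane-2-carboxylic acid | OC(=O)[C@@]1(C)O[C@@H]1C | intermediate
25 | (2S,3R)-2,3-dimethyloxirane-2-carboxylic 2,4,6-trichlorobenzoic anhydride (not isolated) | O=C(OC(=O)[C@@]1(C)O[C@@H]1C)c1c(Cl)cc(Cl)cc1Cl | intermediate
26 | CNP0165580.2, the 8-O-[(2S,3R)-2,3-dimethyloxirane-2-carbonyl] ester of 21 | C=C1C(=O)O[C@@H]2/C=C(/C)CC[C@@H]3O[C@]3(C)C[C@@H](OC(=O)[C@@]3(C)O[C@@H]3C)[C@@H]12 | target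

**Step count**
Total: 18 steps. Longest linear sequence: 15 steps (steps 1–4, 6–15 and 18; 1 → 2 → 3 → 5 → 6 → 11 → 12 → 13 → 14 → 16 → 17 → 18 → 19 → 20 → 21 → 26).

**Steps most likely to fail**

Step 14 (ring-closing metathesis). The ring may fail to close because the trans-fused lactone holds the two olefins apart, so that cross-metathesis to oligomers takes over, or the olefin may form with the wrong geometry. The fallback reverses the order of the two ring closures. It sets out from 18: the same metathesis on the open-chain acid builds no ring fusion and should give the monocyclic (1S,7R,8R,10R,4Z)-8-[(tert-butyldimethylsilyl)oxy]-1,10-epoxygermacra-4,11(13)-dien-12-oic acid F1. The lactone is then closed on the ring olefin by intramolecular allylic acyloxylation with Pd(OAc)2 and benzoquinone, the reaction type used for acetoxylation of cycloalkenes, with the tethered carboxyl directing C–O bond formation to C6. The route is rejoined at 20.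

Step 13 (allylic C–H lactonization). The carboxylate may add across the olefin instead (oxypalladation to a δ-lactone), the allyl intermediate may lose a β-hydrogen to give a diene, or trans/cis control at C6 may be poor. The fallback forms the same O–C6 bond by selenolactonization and sets out from 18. The terminal olefin is moved one position with [Ir(cod)(PMePh2)2]PF6 activated by H2 to give (3R,4R)-4-[(tert-butyldimethylsilyl)oxy]-2-methylidene-5-[(2R,3S)-2-methyl-3-(3-methylbut-3-en-1-yl)oxiran-2-yl]-3-[(E)-prop-1-en-1-yl]pentanoic acid F2. N-(Phenylseleno)phthalimide then closes the γ-lactone by anti addition in the 5-exo mode to give the (1R)-1-(phenylselanyl)ethyl analogue of 19 F3. Oxidation with H2O2 and syn elimination of the selenoxide away from the ring oxygen restores the vinyl group, and the route is rejoined at 19.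

Step 3 (allyl–allyl coupling). Material may be lost through intramolecular O-alkylation of the alkoxide to a six-membered cyclic ether and through SN2′ attack at C10. The fallback turns the side reaction into the route and sets out from 3: cyclisation on purpose (NaH, THF) gives 4-methyl-3,6-dihydro-2H-pyran F4. Its allylic C–O bond is then coupled with 4 under NiCl2(dppp) catalysis (nickel-catalysed Grignard coupling of allylic ethers), the ring holding the Z geometry until the bond is formed. Work-up of the liberated alkoxide returns the route to 5.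

**Further compounds**
F1 | step 14 | (1S,7R,8R,10R,4Z)-8-[(tert-butyldimethylsilyl)oxy]-1,10-epoxygermacra-4,11(13)-dien-12-oic acid | C=C(C(=O)O)[C@H]1C/C=C(/C)CC[C@@H]2O[C@]2(C)C[C@H]1O[Si](C)(C)C(C)(C)C
F2 | step 13 | (3R,4R)-4-[(tert-butyldimethylsilyl)oxy]-2-methylidene-5-[(2R,3S)-2-methyl-3-(3-methylbut-3-en-1-yl)oxiran-2-yl]-3-[(E)-prop-1-en-1-yl]pentanoic acid | C=C(C(=O)O)[C@@H](/C=C/C)[C@H](O[Si](C)(C)C(C)(C)C)C[C@@]1(C)O[C@H]1CCC(C)=C
F3 | step 13 | (1R)-1-(phenylselanyl)ethyl analogue of 19 (vinyl group replaced, other centers as in 19) | C=C1C(=O)O[C@H]([C@@H](C)[Se]c2ccccc2)[C@H]1[C@H](O[Si](C)(C)C(C)(C)C)C[C@@]3(C)O[C@H]3CCC(C)=C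
F4 | step 3 | 4-methyl-3,6-dihydro-2H-pyran | CC1=CCOCC1
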